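## Retrosynthetic overview

1. Target 23 ⇐ acetylation of diol 22 ⇐ hydroxyl-directed hydrogenation of a C7-isopropenyl diene, made by Suzuki coupling of the C7 enol triflate (C7 ketone unmasked from a dioxolane).
2. C5–H and C6–OH ⇐ α-face hydroboration of the Δ5 tertiary allylic alcohol 12; the C4 carbinol ⇐ α-face MeMgBr addition to enone 11.
3. Enone 11 ⇐ dihydroxylation, oxidation and dehydration of the Δ4 ketal 8, itself from ketalization (with alkene shift) of bromo enone 7.
4. Equatorial C1–Br ⇐ Appel inversion of the axial alcohol 6 ⇐ ketoreductase reduction of (R)-Wieland–Miescher ketone 5.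
5. Ring order: ring A is the starting 2-methylcyclohexane-1,3-dione; ring B is annulated by Michael addition to methyl vinyl ketone and an organocatalytic asymmetric aldol condensation that sets C10.

Convention (assumed): positions follow the eudesmane numbering of the target (C1 = CHBr, C4 = C(CH3)OH, C5 = ring-fusion CH, C6 = CHOAc, C7 = CH(iPr), C10 = C(CH3)). β is the face of the C10 methyl, α the opposite face. In this numbering the target is (1R,4S,5S,6S,7S,10R): 1β-Br, 4β-OH/4α-CH3, 5α-H, 6α-OAc, 7β-iPr, 10β-CH3.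

## Route

Step 1
Reactants: 1 2-methylcyclohexane-1,3-dione; 2 methyl vinyl ketone (but-3-en-2-one)
Product: 3 2-methyl-2-(3-oxobutyl)cyclohexane-1,3-dione
Conditions: Et3N (1 mol%), neat, rt
Reagents that add atoms: none
Why: Base-catalysed Michael addition of the acidic 2-alkyl-1,3-dione to the enone gives the achiral, prochiral triketone by C-alkylation.

Step 2
Reactants: 3 2-methyl-2-(3-oxobutyl)cyclohexane-1,3-dione
Product: 5 (R)-Wieland–Miescher ketone, via bicyclic ketol 4 (not isolated)
Conditions: N-tosyl-(Ra)-binam-D-prolinamide (2 mol%), PhCO2H (2.5 mol%), neat, rt; recrystallize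
Reagents that add atoms: none
Why: Enamine-mediated intramolecular aldol condensation (Hajos–Parrish–Eder–Sauer–Wiechert type Robinson annulation) in which the chiral prolinamide differentiates the two enantiotopic ring carbonyls and sets C10 as R (the enantiomeric catalyst is the one known to give the S ketone).

Step 3
Reactants: 5 (R)-Wieland–Miescher ketone
Product: 6 1α-hydroxy enone, (4aR,5S)-5-hydroxy-4a-methyl-4,4a,5,6,7,8-hexahydronaphthalen-2(3H)-one
Conditions: ketoreductase (NADPH-dependent, (S)-selective), NADP+ (cat.), iPrOH (10% v/v), phosphate buffer pH 7, 30 °C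
Reagents that add atoms: none
Why: Enzymatic carbonyl reduction by a Prelog-type ketoreductase (chosen by screening) reduces only the saturated C1 ketone and gives the axial 1α-alcohol (1S) that hydride reagents do not deliver, while the minor enantiomer of 5 ends up as a separable diastereomer.

Step 4
Reactants: 6 1α-hydroxy enone
Product: 7 1β-bromo enone, (4aR,5R)-5-bromo-4a-methyl-4,4a,5,6,7,8-hexahydronaphthalen-2(3H)-one
Conditions: PPh3, CBr4, toluene, 0 °C to 60 °C
Reagents that add atoms: carbon tetrabromide (BrC(Br)(Br)Br)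
Why: Appel reaction in which bromide displaces the axial oxyphosphonium group by SN2 with inversion, giving the equatorial 1β-bromide (1R), which has no anti-periplanar hydrogen and is therefore robust to the later basic steps.

Step 5
Reactants: 7 1β-bromo enone
Product: 8 Δ4 bromo ketal (C4=C5 alkene, 1,3-dioxolane at C7)
Conditions: HOCH2CH2OH, p-TsOH (cat.), benzene, reflux (Dean–Stark)
Reagents that add atoms: ethylene glycol (OCCO)
Why: Acid-catalysed ketalization of the enone goes through the dienol ether and, as with steroidal 4-en-3-ones, gives the β,γ-unsaturated dioxolane, which masks C7 and moves the alkene to C4=C5.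

Step 6
Reactants: 8 Δ4 bromo ketal
Product: 9 4α,5α-diol
Conditions: OsO4 (5 mol%), NMO, pyridine, acetone/H2O, 40 °C
Reagents that add atoms: OsO4 (O=[Os](=O)(=O)=O); N-methylmorpholine N-oxide (C[N+]1([O-])CCOCC1); water (O)
Why: Upjohn syn-dihydroxylation of the only alkene from the α face opposite the angular methyl places oxygen on C4 and C5; the configuration of these two centres is erased in the next two steps.

Step 7
Reactants: 9 4α,5α-diol
Product: 10 5α-hydroxy-4-ketone
Conditions: Dess–Martin periodinane, pyridine, CH2Cl2, rt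
Reagents that add atoms: none
Why: Dess–Martin oxidation converts the secondary C4 alcohol to the ketone, the tertiary C5 alcohol cannot be oxidised, and the buffered medium spares the ketal.

Step 8
Reactants: 10 5α-hydroxy-4-ketone
Product: 11 Δ5-4-ketone (C4(=O)–C5=C6 enone)
Conditions: SOCl2, pyridine, 0 °C
Reagents that add atoms: none
Why: Chlorosulfite formation at the axial tertiary 5α-OH and anti-periplanar E2 loss of the axial 6β-H, the only β-hydrogen available, gives the conjugated enone regiospecifically (as in 5α-hydroxy-6-keto steroids).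

Step 9
Reactants: 11 Δ5-4-ketone
Product: 12 tertiary allylic alcohol (4β-OH, 4α-CH3, C5=C6)
Conditions: MeMgBr, CeCl3, THF, −78 °C
Reagents that add atoms: methylmagnesium bromide (C[Mg]Br)
Why: Cerium-mediated Grignard 1,2-addition to the enone carbonyl occurs from the α face because the β face of C4 is blocked 1,3 by the axial C10 methyl, giving 4α-CH3/4β-OH (4S).

Step 10
Reactants: 12 tertiary allylic alcohol
Product: 14 4β,6α-diol ketal, via C6 alkylborane 13 (not isolated)
Conditions: BH3·THF (excess), THF, 0 °C to rt; then NaOH, H2O2, 0 °C to rt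
Reagents that add atoms: hydrogen peroxide (OO)
Why: Hydroboration–oxidation adds H and B syn and anti-Markovnikov from the α face (the β face is screened by the C10 methyl and the axial C4 oxygen), setting 5α-H (trans-decalin, 5S) and, after oxidation with retention, 6α-OH (6R).

Step 11
Reactants: 14 4β,6α-diol ketal
Product: 15 6α-hydroxy-7-ketone
Conditions: 2 M HCl, THF, 40 °C
Reagents that add atoms: water (O)
Why: Acid-catalysed ketal hydrolysis frees the C7 ketone, and short treatment with dilute acid leaves the equatorial bromide and both alcohols intact and limits α-ketol isomerization.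

Step 12
Reactants: 15 6α-hydroxy-7-ketone
Product: 16 bis(triethylsilyl) ether
Conditions: Et3SiOTf, 2,6-lutidine, CH2Cl2, −78 °C to 0 °C
Reagents that add atoms: triethylsilyl trifluoromethanesulfonate (CC[Si](CC)(CC)OS(=O)(=O)C(F)(F)F)
Why: Silyl triflate silylation protects both the secondary and the hindered tertiary hydroxyl so that only the ketone reacts with base in the next step.

Step 13
Reactants: 16 bis(triethylsilyl) ether
Product: 18 C7 enol triflate, via potassium enolate 17 (not isolated)
Conditions: KN(SiMe3)2 added to 16 and PhNTf2, THF, −78 °C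
Reagents that add atoms: N-phenylbis(trifluoromethanesulfonimide) (O=S(=O)(N(c1ccccc1)S(=O)(=O)C(F)(F)F)C(F)(F)F)
Why: Kinetic deprotonation at the unhindered C8 methylene (C6 is a shielded silyloxy methine) and immediate O-triflation of the enolate give the C7=C8 enol triflate.

Step 14
Reactants: 18 C7 enol triflate; 19 isopropenylboronic acid pinacol ester
Product: 20 bis-silylated C7-isopropenyl diene
Conditions: Pd(dppf)Cl2 (5 mol%), K3PO4, dioxane/H2O, 60 °C
Reagents that add atoms: none
Why: Suzuki–Miyaura cross-coupling of the alkenyl triflate with the alkenylboronate installs the three-carbon unit at C7, and the unactivated secondary alkyl bromide does not react with this catalyst.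

Step 15
Reactants: 20 bis-silylated C7-isopropenyl diene
Product: 21 diene diol
Conditions: HF·pyridine, THF, 0 °C to rt
Reagents that add atoms: none
Why: Fluoride-mediated Si–O cleavage frees the C6 hydroxyl needed to direct the hydrogenation without touching any stereocentre.

Step 16
Reactants: 21 diene diol
Product: 22 1β-bromoeudesmane-4β,6α-diol
Conditions: H2 (1 atm), [Ir(cod)(PCy3)(py)]PF6 (10 mol%), CH2Cl2, rt
Reagents that add atoms: none
Why: Hydroxyl-directed homogeneous hydrogenation, in which the cationic iridium catalyst binds the allylic 6α-OH and delivers hydrogen to C7 from the α face (also the open face), gives the equatorial 7β-isopropyl group (7S) without C–Br hydrogenolysis.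

Step 17
Reactants: 22 1β-bromoeudesmane-4β,6α-diol
Product: 23 target acetate
Conditions: Ac2O, DMAP (cat.), pyridine, rt
Reagents that add atoms: acetic anhydride (CC(=O)OC(C)=O)
Why: DMAP-catalysed acylation esterifies the secondary C6 alcohol while the hindered tertiary C4 alcohol is not acylated.

## Compound list

1 | 2-methylcyclohexane-1,3-dione | CC1C(=O)CCCC1=O | starting material
2 | but-3-en-2-one (methyl vinyl ketone) | CC(=O)C=C | starting material
3 | 2-methyl-2-(3-oxobutyl)cyclohexane-1,3-dione | CC(=O)CCC1(C)C(=O)CCCC1=O | intermediate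
4 | (4aR,8aR)-4a-hydroxy-8a-methyloctahydronaphthalene-1,6-dione (cis-fused ketol, OH and CH3 cis) | O=C1C[C@@]2(O)[C@@](C)(CC1)C(=O)CCC2 | intermediate (not isolated)
5 | (R)-Wieland–Miescher ketone, (8aR)-8a-methyl-3,4,8,8a-tetrahydronaphthalene-1,6(2H,7H)-dione | O=C1C=C2[C@@](C)(CC1)C(=O)CCC2 | intermediate
6 | (4aR,5S)-5-hydroxy-4a-methyl-4,4a,5,6,7,8-hexahydronaphthalen-2(3H)-one (1α-OH, axial, trans to the C10 methyl) | O=C1C=C2[C@@](C)(CC1)[C@@H](O)CCC2 | intermediate
7 | (4aR,5R)-5-bromo-4a-methyl-4,4a,5,6,7,8-hexahydronaphthalen-2(3H)-one (1β-Br, equatorial) | O=C1C=C2[C@@](C)(CC1)[C@H](Br)CCC2 | intermediate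
8 | 1β-bromo-10β-methyloctal-4-en-7-one ethylene ketal (C4=C5 alkene, 1,3-dioxolane at C7) | C[C@@]12CCC3(OCCO3)CC1=CCC[C@H]2Br | intermediate
9 | 1β-bromo-4α,5α-dihydroxy-10β-methyldecalin-7-one ethylene ketal (trans-fused, cis-diol) | C1[C@]2(O)[C@@](C)(CCC13OCCO3)[C@H](Br)CC[C@H]2O | intermediate
10 | 1β-bromo-5α-hydroxy-10β-methyldecalin-4,7-dione 7-ethylene ketal | C1[C@]2(O)[C@@](C)(CCC13OCCO3)[C@H](Br)CCC2=O | intermediate
11 | 1β-bromo-10β-methyloctal-5-ene-4,7-dione 7-ethylene ketal (C4 ketone conjugated with C5=C6) | C1=C2[C@@](C)(CCC13OCCO3)[C@H](Br)CCC2=O | intermediate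
12 | 1β-bromo-4β-hydroxy-4α,10β-dimethyloctal-5-en-7-one ethylene ketal | C1=C2[C@@](C)(CCC13OCCO3)[C@H](Br)CC[C@]2(C)O | intermediate
13 | C6 alkylborane of 12 (6α-BH2, 5α-H; C4 oxygen as O–BH2) | B[C@@H]1[C@@H]2[C@@](C)(CCC13OCCO3)[C@H](Br)CC[C@]2(C)OB | intermediate (not isolated)
14 | 1β-bromo-4β,6α-dihydroxy-4α,10β-dimethyl-trans-decalin-7-one ethylene ketal (5α-H) | O[C@@H]1[C@@H]2[C@@](C)(CCC13OCCO3)[C@H](Br)CC[C@]2(C)O | intermediate
15 | 1β-bromo-4β,6α-dihydroxy-4α,10β-dimethyl-trans-decalin-7-one | O[C@@H]1[C@@H]2[C@@](C)(CCC1=O)[C@H](Br)CC[C@]2(C)O | intermediate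
16 | bis(triethylsilyl) ether of 15 (4β-OSiEt3, 6α-OSiEt3) | CC[Si](CC)(CC)O[C@@H]1[C@@H]2[C@@](C)(CCC1=O)[C@H](Br)CC[C@]2(C)O[Si](CC)(CC)CC | intermediate
17 | potassium C7(O)=C8 enolate of 16 | CC[Si](CC)(CC)O[C@@H]1[C@@H]2[C@@](C)(CC=C1[O-])[C@H](Br)CC[C@]2(C)O[Si](CC)(CC)CC.[K+] | intermediate (not isolated)
18 | C7=C8 enol triflate of 16 | CC[Si](CC)(CC)O[C@@H]1[C@@H]2[C@@](C)(CC=C1OS(=O)(=O)C(F)(F)F)[C@H](Br)CC[C@]2(C)O[Si](CC)(CC)CC | intermediate
19 | 4,4,5,5-tetramethyl-2-(prop-1-en-2-yl)-1,3,2-dioxaborolane (isopropenylboronic acid pinacol ester) | CC(=C)B1OC(C)(C)C(C)(C)O1 | starting material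
20 | 1β-bromo-7-isopropenyl-4α,10β-dimethyl-4β,6α-bis(triethylsilyloxy)octal-7-ene (5α-H) | CC[Si](CC)(CC)O[C@@H]1[C@@H]2[C@@](C)(CC=C1C(C)=C)[C@H](Br)CC[C@]2(C)O[Si](CC)(CC)CC | intermediate
21 | 1β-bromo-7-isopropenyl-4α,10β-dimethyloctal-7-ene-4β,6α-diol (5α-H) | O[C@@H]1[C@@H]2[C@@](C)(CC=C1C(C)=C)[C@H](Br)CC[C@]2(C)O | intermediate
22 | (1R,4S,5S,6S,7S,10R)-1-bromoeudesmane-4,6-diol (1β-Br, 4β-OH, 6α-OH, 7β-iPr) | O[C@@H]1[C@@H]2[C@@](C)(CC[C@H]1C(C)C)[C@H](Br)CC[C@]2(C)O | intermediate
23 | (1S,2S,4aR,5R,8S,8aS)-5-bromo-8-hydroxy-4a,8-dimethyl-2-(propan-2-yl)decahydronaphthalen-1-yl acetate | CC(=O)O[C@@H]1[C@@H]2[C@@](C)(CC[C@H]1C(C)C)[C@H](Br)CC[C@]2(C)O | target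

## Step count and weakest steps

Total step count: 17. Longest linear sequence: 17 steps (1 to 23; boronate 19 enters at step 14).

Most likely to fail, step 4: the Appel inversion is at a secondary carbinol next to the quaternary C10, so elimination to the C1=C2 alkene or a methyl shift can compete with substitution. The fallback sets out from 6 and activates the alcohol as the isolated axial C1 triflate F1 (Tf2O, pyridine, CH2Cl2, −30 °C). F1 is then displaced with Bu4NBr in toluene at 0 °C to rt, an SN2 on a discrete sulfonate by a naked bromide in a non-ionizing solvent instead of through an oxyphosphonium ion. It comes back to the route at 7.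

Second, step 10: the hydroboration of a hindered trisubstituted alkene next to a ketal and a free tertiary alcohol may be slow or less face-selective than expected. The fallback sets out from 11 and uses nucleophilic epoxidation (t-BuOOH, DBU, CH2Cl2) from the α face to give the 5α,6α-epoxy ketone F2. SmI2 in THF/MeOH at −78 °C then cleaves the C5–O bond to give the trans-fused 6α-hydroxy-4-ketone F3. Addition of MeMgBr/CeCl3 to C4 from the α face gives 14, where it comes back to the route (12 and 13 are bypassed).

Third, step 11: hydrolysis of a ketal that carries an α-hydroxyl is slow, and forcing it risks α-ketol isomerization or loss of the tertiary alcohol. The fallback sets out from 12, whose ketal is not retarded, and hydrolyses it (PPTS, wet acetone) to the γ-hydroxy enone F4. Conjugate reduction with [(Ph3P)CuH]6 and trapping with Me3SiCl delivers hydride to C5 from the α face and gives the trimethylsilyl enol ether F5. Rubottom oxidation (mCPBA, NaHCO3, CH2Cl2, then dilute acid) from the α face gives 15, where it comes back to the route (13 and 14 are bypassed).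

## Further compounds

F1 | step 4 | C1 α-triflate of 6, (4aR,5S)-4a-methyl-2-oxo-2,3,4,4a,5,6,7,8-octahydronaphthalen-5-yl trifluoromethanesulfonate | O=C1C=C2[C@@](C)(CC1)[C@@H](OS(=O)(=O)C(F)(F)F)CCC2
F2 | step 10 | 1β-bromo-5α,6α-epoxy-10β-methyldecalin-4,7-dione 7-ethylene ketal | O1[C@@H]2[C@@]13[C@@](C)(CCC24OCCO4)[C@H](Br)CCC3=O
F3 | step 10 | 1β-bromo-6α-hydroxy-10β-methyl-trans-decalin-4,7-dione 7-ethylene ketal (5α-H) | O[C@@H]1[C@@H]2[C@@](C)(CCC13OCCO3)[C@H](Br)CCC2=O
F4 | step 11 | 1β-bromo-4β-hydroxy-4α,10β-dimethyloctal-5-en-7-one (γ-hydroxy enone) | O=C1C=C2[C@@](C)(CC1)[C@H](Br)CC[C@]2(C)O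
F5 | step 11 | 1β-bromo-4α,10β-dimethyl-7-(trimethylsilyloxy)-trans-octal-6-en-4β-ol (5α-H, C6=C7 silyl enol ether) | C[Si](C)(C)OC1=C[C@@H]2[C@@](C)(CC1)[C@H](Br)CC[C@]2(C)O
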